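**Plan**

Numbering used throughout: ring carbons C1 (methacryloyloxy carbinol), C2, C3 (methyl carbinol), C4, C5 (acetoxy carbinol), C6=C7 (methyl on C7), C8=C9 (C9 carries the lactone oxygen), C10; lactone carbons C11 (bearing C13H2OH) and C12 (C=O).
Retrosynthetic cuts, in order: the C13 silyl ether and the two esters; C5–H (back to a ketone); the N–O bond of an isoxazoline; C8=C9 and C12=O (enol lactone back to a 2,3,4-trisubstituted furan); then C4–C5 together with C3–O (nitrile oxide cycloaddition); C8–C9 (furan α-alkylation); C1–C2 (methallylation).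
Enabling feature: the triad C3(OH)(CH3)–C4H2–C5(O), a tertiary methyl carbinol 1,3 to an oxygenated allylic carbon across an unsubstituted CH2, is the retron of a 5-methyl-2-isoxazoline, that is, of a C5 nitrile oxide adding to a C3(CH3)=C4H2 methallyl end. The five-membered ring fused at C9=C10 (carried as a furan) and the E-C6=C7 bond preorganise the chain.
Forward: the furan ring is present from the start; C1–C2 and then C8–C9 attach the two side chains; one cycloaddition closes the ten-membered carbocycle and the isoxazoline together; the furan is then oxygenated and dehydrated to the enol lactone, the isoxazoline is opened, and C1 esterification, C5 reduction, C5 acetylation and desilylation finish.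
Stereochemistry: C1 by reagent-controlled allylboration; C3 relayed from C1 in the cycloaddition; C5 by oxazaborolidine-catalysed ketone reduction; E-C6=C7 from a stabilised Wittig reaction; C8=C9 geometry imposed by the ring.

Key step: step 9

**Route**

Step 1
Reactants: 1 2,2-dimethoxyacetaldehyde; 2 ethyl 2-(triphenylphosphoranylidene)propanoate
Product: 3 ethyl (E)-4,4-dimethoxy-2-methylbut-2-enoate
Conditions: CH2Cl2/H2O, rt
Reagents that add atoms: none
Why: Wittig olefination with a stabilised, α-branched ylide should give the E-trisubstituted enoate (acetal carbon trans to the ester), which fixes the later C6=C7 geometry.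

Step 2
Reactants: 3 ethyl (E)-4,4-dimethoxy-2-methylbut-2-enoate
Product: 4 (E)-4,4-dimethoxy-2-methylbut-2-en-1-ol
Conditions: i-Bu2AlH, CH2Cl2, −78 °C
Reagents that add atoms: none
Why: Low-temperature hydride reduction of the conjugated ester should give the allylic alcohol without touching the acetal or the alkene geometry.

Step 3
Reactants: 4 (E)-4,4-dimethoxy-2-methylbut-2-en-1-ol
Product: 6 (E)-4-bromo-1,1-dimethoxy-3-methylbut-2-ene, via allylic methanesulfonate 5 (not isolated)
Conditions: MsCl, Et3N, THF, −40 °C; then LiBr, 0 °C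
Reagents that add atoms: lithium bromide, [Li+].[Br-]; methanesulfonyl chloride, CS(=O)(=O)Cl (carried only by 5)
Why: Sulfonylation followed by SN2 displacement with bromide (Finkelstein-type) converts the primary allylic alcohol into the bromide under non-acidic conditions that spare the dimethyl acetal.

Step 4
Reactants: 7 furan-3,4-diyldimethanol
Product: 8 [4-(triisopropylsilyloxymethyl)furan-3-yl]methanol
Conditions: NaH (1 equiv), THF, 0 °C → rt; then i-Pr3SiCl
Reagents that add atoms: chlorotriisopropylsilane, CC(C)[Si](Cl)(C(C)C)C(C)C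
Why: Monosilylation of a symmetrical diol through its sparingly soluble monosodium alkoxide should differentiate the two hydroxymethyl groups (the later C1 and C13).

Step 5
Reactants: 8 [4-(triisopropylsilyloxymethyl)furan-3-yl]methanol
Product: 9 4-(triisopropylsilyloxymethyl)furan-3-carbaldehyde
Conditions: MnO2, CH2Cl2, rt
Reagents that add atoms: none
Why: Manganese dioxide oxidises the furylmethyl (benzylic-type) alcohol to the aldehyde and should stop at that level.

Step 6
Reactants: 9 4-(triisopropylsilyloxymethyl)furan-3-carbaldehyde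
Product: 11 (R)-3-methyl-1-[4-(triisopropylsilyloxymethyl)furan-3-yl]but-3-en-1-ol, via borinate ester 10 (not isolated)
Conditions: (+)-B-methoxydiisopinocampheylborane, CH2=C(CH3)CH2MgCl, Et2O, −78 °C → rt; then 9, −78 °C; then NaOH, H2O2
Reagents that add atoms: methallylmagnesium chloride, C=C(C)C[Mg]Cl; (+)-B-methoxydiisopinocampheylborane, COB([C@H]1C[C@H]2C[C@@H]([C@@H]1C)C2(C)C)[C@H]1C[C@H]2C[C@@H]([C@@H]1C)C2(C)C (carried only by 10)
Why: Asymmetric allylboration (Brown methallylation) through a chair Zimmerman–Traxler transition state, in which the borane derived from (−)-α-pinene is expected to add to the Re face of the aryl-type aldehyde as it does with benzaldehyde, sets C1 as (R), and oxidative work-up cleaves the borinate.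

Step 7
Reactants: 11 (R)-3-methyl-1-[4-(triisopropylsilyloxymethyl)furan-3-yl]but-3-en-1-ol; 6 (E)-4-bromo-1,1-dimethoxy-3-methylbut-2-ene
Product: 14 (R)-2-[(E)-4,4-dimethoxy-2-methylbut-2-enyl]-3-[3-methyl-1-(triethylsilyloxy)but-3-enyl]-4-(triisopropylsilyloxymethyl)furan, via dilithio species 12 (not isolated), via lithium alkoxide 13 (not isolated)
Conditions: n-BuLi (2.1 equiv), THF, −78 → 0 °C; then 6, −78 °C → rt; then Et3SiCl, 0 °C
Reagents that add atoms: chlorotriethylsilane, CC[Si](Cl)(CC)CC; n-butyllithium, [Li]CCCC (lithium carried only by 12 and 13)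
Why: The lithium alkoxide should direct the second equivalent of base to the adjacent furan α-position C9 (directed ortho-lithiation of a 3-furylcarbinol; the bulky, weakly coordinating silyl ether shields C12), the furyllithium displaces the primary allylic bromide by SN2 to form C8–C9, and the alkoxide is silylated in the same flask.

Step 8
Reactants: 14 (R)-2-[(E)-4,4-dimethoxy-2-methylbut-2-enyl]-3-[3-methyl-1-(triethylsilyloxy)but-3-enyl]-4-(triisopropylsilyloxymethyl)furan
Product: 16 (1R)-aldoxime [C5H=NOH on the E-C6=C7 side chain; oxime drawn E], via enal 15 (not isolated)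
Conditions: NH2OH·HCl, NaOAc, THF/H2O, rt
Reagents that add atoms: hydroxylamine hydrochloride, NO.Cl; water, O (carried only by 15)
Why: The allylic dimethyl acetal should hydrolyse in the weakly acidic hydroxylamine buffer and the enal condenses to the aldoxime (either oxime geometry serves), while both silyl ethers survive.

Step 9
Reactants: 16 (1R)-aldoxime
Product: 19 (1R,3S)-isoxazoline-bridged furano-macrocycle [ten-membered ring C1–C10 fused to the furan at C9–C10; C3–O–N=C5 bridge; E-C6=C7; C1 OSiEt3; C13 OSi(i-Pr)3], via hydroximoyl chloride 17 (not isolated), via nitrile oxide 18 (not isolated)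
Conditions: aq. NaOCl, CH2Cl2, 0 °C → rt, 16 added by syringe pump (about 2 mM)
Reagents that add atoms: sodium hypochlorite, [Na+].[O-]Cl (chlorine carried only by 17)
Why: Hypochlorite chlorinates the oxime to hydroximoyl chloride 17, base removes HCl to give nitrile oxide 18, and the dipole adds in one concerted, asynchronous [3+2] event across the C3=C4 methallyl terminus of the same molecule, carbon to C4 and oxygen to C3. The closest known reaction type is the intramolecular nitrile oxide–olefin cycloaddition used as a masked macro-aldol, in which long-tethered alkenyl nitrile oxides close medium and large carbocycles as bridged 2-isoxazolines. Two rings close: the isoxazoline (C3, C4, C5, N, O) by the concerted cycloaddition, and the ten-membered carbocycle in the endo (bridged) mode through the new C4–C5 bond, with the furan C9=C10 bond as a cis clamp and E-C6=C7 as a rigid spacer that hold C5 near C4. The one new stereocentre, C3, is controlled by C1: the tether leaves C1 toward the dipole, the small C1–H bond lies over the forming heterocycle and the bulky triethylsilyloxy group points to the periphery, an arrangement that should place the new C3–O bond anti to C1–O, i.e. (3S) from (1R). The step needs regioselectivity (oxygen to the substituted alkene carbon, secured by the 1,1-disubstitution, since the alternative fused mode would have to form a quaternary C–C bond in a nine-membered ring), chemoselectivity (the furan and the conjugated C6=C7 bond are poor dipolarophiles and out of reach, and basic hypochlorite should chlorinate the oximate faster than the furan) and ring closure in preference to furoxan formation (secured by slow addition at high dilution). C5 leaves the step at the ketone oxidation level, so the single event delivers the ring, the C3–O bond and the handle for the C5 carbinol.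

Step 10
Reactants: 19 (1R,3S)-isoxazoline-bridged furano-macrocycle
Product: 21 (1R,3S)-γ-hydroxybutenolide [C12 lactone carbonyl; C9 lactol as both epimers; isoxazoline intact], via furan endoperoxide 20 (not isolated)
Conditions: O2, visible light, 5,10,15,20-tetraphenylporphyrin (cat.), i-Pr2NEt, CH2Cl2, −78 °C → rt
Reagents that add atoms: dioxygen, O=O
Why: Singlet oxygen should add [4+2] across the electron-rich trisubstituted furan much faster than it reacts with the conjugated C6=C7 bond, and base-induced Kornblum–DeLaMare fragmentation of the endoperoxide at its only bridgehead C–H (C12) gives the C12 carbonyl and the C9 lactol with a single possible regiochemistry.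

Step 11
Reactants: 21 (1R,3S)-γ-hydroxybutenolide
Product: 23 (1R,3S)-ylidene butenolide [E-C8=C9 enol lactone; isoxazoline intact; C1 OSiEt3; C13 OSi(i-Pr)3], via lactol methanesulfonate 22 (not isolated)
Conditions: MsCl, Et3N, CH2Cl2, −20 → 0 °C
Reagents that add atoms: methanesulfonyl chloride, CS(=O)(=O)Cl (carried only by 22)
Why: Sulfonylation of the lactol hydroxyl, loss of methanesulfonate assisted by the ring oxygen and removal of an allylic C8 proton should give the conjugated enol lactone, and the ten-membered ring allows only the geometry with C7 cis to C10, the contra-thermodynamic E isomer that an acyclic precursor would not give.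

Step 12
Reactants: 23 (1R,3S)-ylidene butenolide
Product: 26 (1R,3R)-1,3-dihydroxy-5-ketone [C1 OH; C3 OH tertiary; C5=O conjugated with C6=C7–C8=C9; C13 OSi(i-Pr)3], via β-hydroxy imine 24 (not isolated), via silyl ether ketone 25 (not isolated)
Conditions: Mo(CO)6, MeCN/H2O, 80 °C; then HF·pyridine, pyridine, THF, 0 °C
Reagents that add atoms: water, O
Why: Mo(CO)6 cleaves the N–O bond reductively and the β-hydroxy imine hydrolyses in the wet medium to unveil the masked aldol (C3 tertiary carbinol and C5 ketone, configuration at C3 retained), after which buffered fluoride should remove the secondary triethylsilyl ether much faster than the primary triisopropylsilyl ether.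

Step 13
Reactants: 26 (1R,3R)-1,3-dihydroxy-5-ketone
Product: 27 (1R,3R)-C1 methacrylate of the 5-ketone
Conditions: methacrylic anhydride, Et3N, 4-(dimethylamino)pyridine (cat.), CH2Cl2, 0 °C
Reagents that add atoms: methacrylic anhydride, C=C(C)C(=O)OC(=O)C(C)=C
Why: Nucleophile-catalysed acylation of the only secondary hydroxyl, the tertiary C3 hydroxyl being too hindered to react at 0 °C.

Step 14
Reactants: 27 (1R,3R)-C1 methacrylate of the 5-ketone
Product: 28 (1R,3S,5S)-C5 alcohol
Conditions: (R)-2-methyl-CBS-oxazaborolidine [(3aR)-1-methyl-3,3-diphenyltetrahydro-3H-pyrrolo[1,2-c][1,3,2]oxazaborole] (0.5 equiv), catecholborane, toluene, −78 °C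
Reagents that add atoms: none
Why: Corey–Bakshi–Shibata reduction, in which the ketone binds the catalyst with the dienyl group as the large substituent and the (R)-catalyst should deliver hydride to the face that gives the (5S)-alcohol under reagent control, in the 1,2-sense and without touching the lactone or the methacrylate.

Step 15
Reactants: 28 (1R,3S,5S)-C5 alcohol
Product: 29 (1R,3S,5S)-C5 acetate [C13 triisopropylsilyl ether of the target]
Conditions: Ac2O, pyridine, CH2Cl2, 0 °C → rt
Reagents that add atoms: acetic anhydride, CC(=O)OC(C)=O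
Why: Acetylation of the secondary allylic alcohol under conditions that leave the tertiary C3 hydroxyl free.

Step 16
Reactants: 29 (1R,3S,5S)-C5 acetate
Product: 30 CNP0246543.2
Conditions: HF·pyridine, pyridine, THF, 0 °C → rt
Reagents that add atoms: none
Why: Buffered fluoride cleaves the primary silyl ether under mildly acidic conditions that should cause neither acyl migration nor opening of the enol lactone.

**Compound list**

1 | 2,2-dimethoxyacetaldehyde | COC(OC)C=O | starting material
2 | ethyl 2-(triphenylphosphoranylidene)propanoate | CCOC(=O)C(C)=P(c1ccccc1)(c1ccccc1)c1ccccc1 | starting material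
3 | ethyl (E)-4,4-dimethoxy-2-methylbut-2-enoate | CCOC(=O)/C(C)=C/C(OC)OC | intermediate
4 | (E)-4,4-dimethoxy-2-methylbut-2-en-1-ol | OC/C(C)=C/C(OC)OC | intermediate
5 | (E)-4,4-dimethoxy-2-methylbut-2-enyl methanesulfonate | CS(=O)(=O)OC/C(C)=C/C(OC)OC | intermediate (not isolated)
6 | (E)-4-bromo-1,1-dimethoxy-3-methylbut-2-ene (becomes C8, C7 with its methyl, C6, C5) | BrC/C(C)=C/C(OC)OC | intermediate
7 | furan-3,4-diyldimethanol | OCc1cocc1CO | starting material
8 | [4-(triisopropylsilyloxymethyl)furan-3-yl]methanol | OCc1cocc1CO[Si](C(C)C)(C(C)C)C(C)C | intermediate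
9 | 4-(triisopropylsilyloxymethyl)furan-3-carbaldehyde | O=Cc1cocc1CO[Si](C(C)C)(C(C)C)C(C)C | intermediate
10 | diisopinocampheylborinate ester of alcohol 11 | C=C(C)C[C@@H](OB([C@H]1C[C@H]2C[C@@H]([C@@H]1C)C2(C)C)[C@H]1C[C@H]2C[C@@H]([C@@H]1C)C2(C)C)c1cocc1CO[Si](C(C)C)(C(C)C)C(C)C | intermediate (not isolated)
11 | (R)-3-methyl-1-[4-(triisopropylsilyloxymethyl)furan-3-yl]but-3-en-1-ol | C=C(C)C[C@@H](O)c1cocc1CO[Si](C(C)C)(C(C)C)C(C)C | intermediate
12 | C9,O-dilithio derivative of 11 | C=C(C)C[C@@H](O[Li])c1c([Li])occ1CO[Si](C(C)C)(C(C)C)C(C)C | intermediate (not isolated)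
13 | lithium alkoxide of the C9-alkylated alcohol | C=C(C)C[C@@H](O[Li])c1c(C/C(C)=C/C(OC)OC)occ1CO[Si](C(C)C)(C(C)C)C(C)C | intermediate (not isolated)
14 | (R)-2-[(E)-4,4-dimethoxy-2-methylbut-2-enyl]-3-[3-methyl-1-(triethylsilyloxy)but-3-enyl]-4-(triisopropylsilyloxymethyl)furan | C=C(C)C[C@@H](O[Si](CC)(CC)CC)c1c(C/C(C)=C/C(OC)OC)occ1CO[Si](C(C)C)(C(C)C)C(C)C | intermediate
15 | (1R)-enal (C5 aldehyde; E-C6=C7) | C=C(C)C[C@@H](O[Si](CC)(CC)CC)c1c(C/C(C)=C/C=O)occ1CO[Si](C(C)C)(C(C)C)C(C)C | intermediate (not isolated)
16 | (1R)-aldoxime (C5H=NOH) | C=C(C)C[C@@H](O[Si](CC)(CC)CC)c1c(C/C(C)=C/C=N/O)occ1CO[Si](C(C)C)(C(C)C)C(C)C | intermediate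
17 | (1R)-hydroximoyl chloride | C=C(C)C[C@@H](O[Si](CC)(CC)CC)c1c(C/C(C)=C/C(Cl)=N/O)occ1CO[Si](C(C)C)(C(C)C)C(C)C | intermediate (not isolated)
18 | (1R)-nitrile oxide | C=C(C)C[C@@H](O[Si](CC)(CC)CC)c1c(C/C(C)=C/C#[N+][O-])occ1CO[Si](C(C)C)(C(C)C)C(C)C | intermediate (not isolated)
19 | (1R,3S)-isoxazoline-bridged furano-macrocycle | CC[Si](CC)(CC)O[C@@H]1C[C@]2(C)CC(=NO2)/C=C(C)/Cc2occ(CO[Si](C(C)C)(C(C)C)C(C)C)c21 | intermediate
20 | furan endoperoxide of 19 (C9,C12-epidioxide) | CC[Si](CC)(CC)O[C@@H]1C[C@]2(C)CC(=NO2)/C=C(C)/CC23OOC(O2)C(CO[Si](C(C)C)(C(C)C)C(C)C)=C31 | intermediate (not isolated)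
21 | (1R,3S)-γ-hydroxybutenolide (C9 lactol, both epimers) | CC[Si](CC)(CC)O[C@@H]1C[C@]2(C)CC(=NO2)/C=C(C)/CC2(O)OC(=O)C(CO[Si](C(C)C)(C(C)C)C(C)C)=C21 | intermediate
22 | C9 lactol methanesulfonate of 21 | CC[Si](CC)(CC)O[C@@H]1C[C@]2(C)CC(=NO2)/C=C(C)/CC2(OS(C)(=O)=O)OC(=O)C(CO[Si](C(C)C)(C(C)C)C(C)C)=C21 | intermediate (not isolated)
23 | (1R,3S)-ylidene butenolide with isoxazoline bridge | CC[Si](CC)(CC)O[C@@H]1C[C@]2(C)CC(=NO2)/C=C(C)/C=C2/OC(=O)C(CO[Si](C(C)C)(C(C)C)C(C)C)=C21 | intermediate
24 | (1R,3S)-β-hydroxy imine (C5=NH) | CC[Si](CC)(CC)O[C@@H]1C[C@@](C)(O)CC(=N)/C=C(C)/C=C2/OC(=O)C(CO[Si](C(C)C)(C(C)C)C(C)C)=C21 | intermediate (not isolated)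
25 | (1R,3R)-β-hydroxy ketone, C1 triethylsilyl ether | CC[Si](CC)(CC)O[C@@H]1C[C@@](C)(O)CC(=O)/C=C(C)/C=C2/OC(=O)C(CO[Si](C(C)C)(C(C)C)C(C)C)=C21 | intermediate (not isolated)
26 | (1R,3R)-1,3-dihydroxy-5-ketone | O[C@@H]1C[C@@](C)(O)CC(=O)/C=C(C)/C=C2/OC(=O)C(CO[Si](C(C)C)(C(C)C)C(C)C)=C21 | intermediate
27 | (1R,3R)-C1 methacrylate of the 5-ketone | C=C(C)C(=O)O[C@@H]1C[C@@](C)(O)CC(=O)/C=C(C)/C=C2/OC(=O)C(CO[Si](C(C)C)(C(C)C)C(C)C)=C21 | intermediate
28 | (1R,3S,5S)-C5 alcohol | C=C(C)C(=O)O[C@@H]1C[C@@](C)(O)C[C@H](O)/C=C(C)/C=C2/OC(=O)C(CO[Si](C(C)C)(C(C)C)C(C)C)=C21 | intermediate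
29 | (1R,3S,5S)-C5 acetate, C13 triisopropylsilyl ether | C=C(C)C(=O)O[C@@H]1C[C@@](C)(O)C[C@H](OC(C)=O)/C=C(C)/C=C2/OC(=O)C(CO[Si](C(C)C)(C(C)C)C(C)C)=C21 | intermediate
30 | CNP0246543.2 | C=C(C)C(=O)O[C@@H]1C[C@@](C)(O)C[C@H](OC(C)=O)/C=C(C)/C=C2/OC(=O)C(CO)=C21 | target

**Step count and risks**

Total: 16 steps. Longest linear sequence: 13 steps (7 → 30 through steps 4–16; the branch 1 → 6, steps 1–3, joins at step 7).

Step 9 (cycloaddition). What may go wrong: the relay of configuration from C1 may run in the opposite sense, so that the dipole adds to the other face of the C3=C4 bond and the C3 epimer of 19 predominates. Fallback, an enantiomeric relay with late inversion: it sets out from aldehyde 9. Allylboration with the enantiomeric borane, made from (−)-B-methoxydiisopinocampheylborane, gives the (S)-homoallylic alcohol F1. The operations of steps 7 to 12 then give in turn the (S)-acetal F2, the (S)-aldoxime F3, the (1S,3S)-isoxazoline macrocycle F4 (the same intrinsic facial preference now delivers C3 in the configuration of the target), the (1S,3S)-γ-hydroxybutenolide F5, the (1S,3S)-ylidene butenolide F6 and the (1S,3R)-dihydroxy ketone F7. Mitsunobu esterification of F7 with methacrylic acid (PPh3, diisopropyl azodicarboxylate, THF, 0 °C) inverts C1 and installs the ester in one operation, and the sequence comes back to the route at 27.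

Step 7 (lithiation and alkylation). What may go wrong: loss of regiocontrol in the metalation, by deprotonation at C12 beside the silyloxymethyl group or by anionic oxygen-to-carbon silyl migration, competing with the alkoxide-directed lithiation at C9. Fallback, fragment union one stage earlier, at the primary alcohol, where the directing alkoxide is unhindered and C9 metalation is the established behaviour of 3-furylmethanol dianions: it sets out from alcohol 8. Dilithiation and alkylation with 6 (n-BuLi, THF, then 6) give the 2-alkylated furylmethanol F8; MnO2 oxidation gives the aldehyde F9; allylboration as in step 6 gives the (R)-homoallylic alcohol F10; silylation (Et3SiCl, imidazole, CH2Cl2) comes back to the route at 14.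

Step 14 (ketone reduction). What may go wrong: the conformational bias of the ten-membered ring may override the catalyst (mismatched pairing), so that hydride is delivered mainly to the other face of the C5 ketone. Fallback, use of the ring's preference followed by inversion: it sets out from ketone 27. Reduction in the matched sense with the (S)-oxazaborolidine and catecholborane gives the (5R)-alcohol F11, and Mitsunobu reaction with acetic acid (PPh3, diisopropyl azodicarboxylate, toluene, 0 °C) inverts C5 and comes back to the route at acetate 29, so that step 15 is not needed.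

**Further compounds**

F1 | step 9 | (S)-3-methyl-1-[4-(triisopropylsilyloxymethyl)furan-3-yl]but-3-en-1-ol | C=C(C)C[C@H](O)c1cocc1CO[Si](C(C)C)(C(C)C)C(C)C
F2 | step 9 | (S)-2-[(E)-4,4-dimethoxy-2-methylbut-2-enyl]-3-[3-methyl-1-(triethylsilyloxy)but-3-enyl]-4-(triisopropylsilyloxymethyl)furan | C=C(C)C[C@H](O[Si](CC)(CC)CC)c1c(C/C(C)=C/C(OC)OC)occ1CO[Si](C(C)C)(C(C)C)C(C)C
F3 | step 9 | (1S)-aldoxime | C=C(C)C[C@H](O[Si](CC)(CC)CC)c1c(C/C(C)=C/C=N/O)occ1CO[Si](C(C)C)(C(C)C)C(C)C
F4 | step 9 | (1S,3S)-isoxazoline-bridged furano-macrocycle | CC[Si](CC)(CC)O[C@H]1C[C@]2(C)CC(=NO2)/C=C(C)/Cc2occ(CO[Si](C(C)C)(C(C)C)C(C)C)c21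
F5 | step 9 | (1S,3S)-γ-hydroxybutenolide (C9 lactol, both epimers) | CC[Si](CC)(CC)O[C@H]1C[C@]2(C)CC(=NO2)/C=C(C)/CC2(O)OC(=O)C(CO[Si](C(C)C)(C(C)C)C(C)C)=C21
F6 | step 9 | (1S,3S)-ylidene butenolide with isoxazoline bridge | CC[Si](CC)(CC)O[C@H]1C[C@]2(C)CC(=NO2)/C=C(C)/C=C2/OC(=O)C(CO[Si](C(C)C)(C(C)C)C(C)C)=C21
F7 | step 9 | (1S,3R)-1,3-dihydroxy-5-ketone | O[C@H]1C[C@@](C)(O)CC(=O)/C=C(C)/C=C2/OC(=O)C(CO[Si](C(C)C)(C(C)C)C(C)C)=C21
F8 | step 7 | {2-[(E)-4,4-dimethoxy-2-methylbut-2-enyl]-4-(triisopropylsilyloxymethyl)furan-3-yl}methanol | OCc1c(C/C(C)=C/C(OC)OC)occ1CO[Si](C(C)C)(C(C)C)C(C)C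
F9 | step 7 | 2-[(E)-4,4-dimethoxy-2-methylbut-2-enyl]-4-(triisopropylsilyloxymethyl)furan-3-carbaldehyde | O=Cc1c(C/C(C)=C/C(OC)OC)occ1CO[Si](C(C)C)(C(C)C)C(C)C
F10 | step 7 | (R)-1-{2-[(E)-4,4-dimethoxy-2-methylbut-2-enyl]-4-(triisopropylsilyloxymethyl)furan-3-yl}-3-methylbut-3-en-1-ol | C=C(C)C[C@@H](O)c1c(C/C(C)=C/C(OC)OC)occ1CO[Si](C(C)C)(C(C)C)C(C)C
F11 | step 14 | (1R,3S,5R)-C5 alcohol (C5 epimer of 28) | C=C(C)C(=O)O[C@@H]1C[C@@](C)(O)C[C@@H](O)/C=C(C)/C=C2/OC(=O)C(CO[Si](C(C)C)(C(C)C)C(C)C)=C21
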